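The benzene ring of the tetralone is made, not bought. Its C8(OH)–C7(H)–C6(Ph) edge, with the peri ketone C1 on C8a, is read as a 3-acyl-4-hydroxy-6-phenyl-2-pyranone. Its C4a–C5(pyranonyl) edge is read as the enol of a 6-(2-oxoalkyl)pyranone. The key step is an intramolecular, polarity-matched pyranone Diels–Alder reaction that forms C4a–C8a and C5–C6, followed in the same flask by loss of CO2 and silanol. It closes the cyclohexanone ring and the benzene ring in one operation. Its precursor is an open-chain diketone flanked by two pyranones, assembled by two C-acylations of a chiral glutarate half-ester that carries C3.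

Key step: step 3

Numbering remark: carbon atoms are named by the tetralone numbering of the target (C1 ketone, C3 carbinol, C4a/C8a ring fusion, C5 pyranonyl, C6 phenyl, C8 phenol) in all intermediates.
Assumption: 1, 2 and 5 are taken as catalogue compounds; 2 is the (R)-half-ester of 3-silyloxyglutaric acid used for statin side chains.

Step 1
Reactants: 1 4-hydroxy-6-phenyl-2H-pyran-2-one; 2 (3R)-3-[(tert-butyldimethylsilyl)oxy]-5-methoxy-5-oxopentanoic acid
Product: 4 methyl (3R)-3-[(tert-butyldimethylsilyl)oxy]-5-(4-hydroxy-2-oxo-6-phenyl-2H-pyran-3-yl)-5-oxopentanoate, via O-acyl enol ester 3 (not isolated)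
Conditions: DCC (1.1 equiv), DMAP (0.3 equiv), PhMe, rt then 60 °C
Reagents that add atoms: none
Why: Carbodiimide O-acylation of the vinylogous acid 1 should give enol ester 3, which DMAP converts through an acylpyridinium/pyranone-enolate pair into the C3-acyl compound (Steglich-type O-to-C acyl migration, the standard entry to 3-acyl-4-hydroxy-2-pyranones); the methyl ester, the silyl ether and the stereocentre are not involved.

Step 2
Reactants: 4 methyl (3R)-3-[(tert-butyldimethylsilyl)oxy]-5-(4-hydroxy-2-oxo-6-phenyl-2H-pyran-3-yl)-5-oxopentanoate; 5 4-hydroxy-6-methyl-2H-pyran-2-one (triacetic acid lactone)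
Product: 6 4-hydroxy-3-[(3S)-3-[(tert-butyldimethylsilyl)oxy]-6-(4-hydroxy-2-oxo-2H-pyran-6-yl)-5-oxohexanoyl]-6-phenyl-2H-pyran-2-one
Conditions: 5 (3 equiv), LDA (7 equiv), THF, −78 → −20 °C; then 4, −78 → −20 °C; 1 M HCl
Reagents that add atoms: none
Why: Crossed Claisen condensation in which the dianion of 5 should attack the methyl ester through its 6-methyl carbon, while the acylpyranone of 4 is masked in the flask as its lithium enolate and the product is protected from over-addition as its own enolate; the stereocentre is untouched (R to S is a CIP change only).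

Step 3
Reactants: 6 4-hydroxy-3-[(3S)-3-[(tert-butyldimethylsilyl)oxy]-6-(4-hydroxy-2-oxo-2H-pyran-6-yl)-5-oxohexanoyl]-6-phenyl-2H-pyran-2-one
Product: 11 (3S)-3-[(tert-butyldimethylsilyl)oxy]-8-hydroxy-5-(4-hydroxy-2-oxo-2H-pyran-6-yl)-6-phenyl-3,4-dihydronaphthalen-1(2H)-one, via tris-TMS enol ether 7 (not isolated), via bridged lactone cycloadduct 8 (not isolated), via cyclohexadiene 9 (not isolated), via bis-TMS arene 10 (not isolated)
Conditions: BSA (4 equiv), PhMe, 60 °C; then 150 °C (sealed tube); then MeOH, citric acid, rt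
Reagents that add atoms: none
Why: BSA should convert 6 into 7, in which both pyranone hydroxyls are capped and the C4a ketone is held as the silyl enol ether conjugated to the intact pyranone; on heating, this C4a=C5 alkene adds across C3 and C6 of the 3-acyl-4-silyloxy-6-phenylpyranone in an intramolecular [4+2] cycloaddition (8), retro-[4+2] loss of CO2 gives diene 9, 1,2-elimination of Me3SiOH across C4a–C5 gives arene 10, and methanolysis of the two TMS ethers gives 11. The closest known reaction type is the Diels–Alder/CO2-extrusion benzannulation of 3-acyl- and 3-alkoxycarbonyl-2-pyranones with enol ethers, ketene acetals or enamines as alkyne equivalents, here run intramolecularly. The cyclohexanone ring (C1–C2–C3–C4–C4a–C8a) closes through the tether-side bond C4a–C8a of the cycloaddition (four-atom tether, six-membered ring), and the benzene ring (C4a–C5–C6–C7–C8–C8a) through that bond together with C5–C6, becoming aromatic by the two eliminations. No lasting stereocentre is created: C3 sits on the tether and is untouched, and the four transient stereocentres of 8 and both enol ether geometries converge on the same arene. Regiochemistry is fixed by the tether and reinforced by polarity (nucleophilic C5 to the electrophilic phenyl-bearing pyranone C6, oxygenated C4a to the acyl-bearing C3), and the acylated pyranone is the diene because it is the more electron-poor one and the other pyranone has no dienophile within reach. Neutral silylating conditions are chosen because base would divert the 6-(2-oxoalkyl)pyranone to a resorcylate by ring opening and aldol closure and would promote β-elimination of the silyl ether.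

Step 4
Reactants: 11 (3S)-3-[(tert-butyldimethylsilyl)oxy]-8-hydroxy-5-(4-hydroxy-2-oxo-2H-pyran-6-yl)-6-phenyl-3,4-dihydronaphthalen-1(2H)-one
Product: 12 wailupemycin F [(3S)-3,8-dihydroxy-5-(4-hydroxy-2-oxo-2H-pyran-6-yl)-6-phenyl-3,4-dihydronaphthalen-1(2H)-one]
Conditions: 48% aq. HF, MeCN, 0 °C → rt
Reagents that add atoms: none
Why: Acidic fluoride desilylation of a secondary TBS ether, as used for base-sensitive aldols, should free the C3 hydroxyl without a base that could trigger E1cB loss of the C3 oxygen; the configuration brought in with 2 is retained.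

Compound list
1 | 4-hydroxy-6-phenyl-2H-pyran-2-one | O=c1cc(O)cc(-c2ccccc2)o1 | starting material
2 | (3R)-3-[(tert-butyldimethylsilyl)oxy]-5-methoxy-5-oxopentanoic acid | OC(=O)C[C@@H](O[Si](C)(C)C(C)(C)C)CC(=O)OC | starting material
3 | O-acyl enol ester, methyl 2-oxo-6-phenyl-2H-pyran-4-yl (3S)-3-[(tert-butyldimethylsilyl)oxy]pentanedioate | O=C(C[C@@H](O[Si](C)(C)C(C)(C)C)CC(=O)OC)Oc1cc(-c2ccccc2)oc(=O)c1 | intermediate (not isolated)
4 | methyl (3R)-3-[(tert-butyldimethylsilyl)oxy]-5-(4-hydroxy-2-oxo-6-phenyl-2H-pyran-3-yl)-5-oxopentanoate | O=C(C[C@@H](O[Si](C)(C)C(C)(C)C)CC(=O)OC)c1c(O)cc(-c2ccccc2)oc1=O | intermediate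
5 | 4-hydroxy-6-methyl-2H-pyran-2-one (triacetic acid lactone) | Cc1cc(O)cc(=O)o1 | starting material
6 | 4-hydroxy-3-[(3S)-3-[(tert-butyldimethylsilyl)oxy]-6-(4-hydroxy-2-oxo-2H-pyran-6-yl)-5-oxohexanoyl]-6-phenyl-2H-pyran-2-one | O=C(C[C@@H](O[Si](C)(C)C(C)(C)C)CC(=O)Cc1cc(O)cc(=O)o1)c1c(O)cc(-c2ccccc2)oc1=O | intermediate
7 | tris-TMS enol ether of 6 (both pyranone hydroxyls and the C4a enol silylated; enol ether geometry not defined) | O=C(C[C@@H](O[Si](C)(C)C(C)(C)C)CC(O[Si](C)(C)C)=Cc1cc(O[Si](C)(C)C)cc(=O)o1)c1c(O[Si](C)(C)C)cc(-c2ccccc2)oc1=O | intermediate (not isolated)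
8 | bridged lactone cycloadduct (2-oxabicyclo[2.2.2]oct-5-en-3-one fused to the cyclohexanone; new stereocentres transient and not defined) | O=C1C[C@@H](O[Si](C)(C)C(C)(C)C)CC2(O[Si](C)(C)C)C(c3cc(O[Si](C)(C)C)cc(=O)o3)C4(c5ccccc5)C=C(O[Si](C)(C)C)C12C(=O)O4 | intermediate (not isolated)
9 | cyclohexadiene formed from 8 by loss of CO2 (4a-silyloxy-4a,5-dihydro form of 10) | O=C1C[C@@H](O[Si](C)(C)C(C)(C)C)CC2(O[Si](C)(C)C)C(c3cc(O[Si](C)(C)C)cc(=O)o3)C(c3ccccc3)=CC(O[Si](C)(C)C)=C12 | intermediate (not isolated)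
10 | bis-TMS ether of 11 (8-O-TMS and pyranone 4-O-TMS) | O=C1C[C@@H](O[Si](C)(C)C(C)(C)C)Cc2c1c(O[Si](C)(C)C)cc(-c1ccccc1)c2-c1cc(O[Si](C)(C)C)cc(=O)o1 | intermediate (not isolated)
11 | (3S)-3-[(tert-butyldimethylsilyl)oxy]-8-hydroxy-5-(4-hydroxy-2-oxo-2H-pyran-6-yl)-6-phenyl-3,4-dihydronaphthalen-1(2H)-one | O=C1C[C@@H](O[Si](C)(C)C(C)(C)C)Cc2c1c(O)cc(-c1ccccc1)c2-c1cc(O)cc(=O)o1 | intermediate
12 | wailupemycin F, (3S)-3,8-dihydroxy-5-(4-hydroxy-2-oxo-2H-pyran-6-yl)-6-phenyl-3,4-dihydronaphthalen-1(2H)-one | O=C1C[C@@H](O)Cc2c1c(O)cc(-c1ccccc1)c2-c1cc(O)cc(=O)o1 | target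

Total step count: 4. Longest linear sequence: 4 steps (1 and 2 to 12).

Steps most likely to fail

Step 3 (key step). The 4-silyloxy group makes the pyranone diene less electron-poor, so the cycloaddition may be outrun by desilylation, silyl transfer or fragmentation of the chain, or the bridged lactone may revert instead of losing CO2. The fallback sets out from 6 and comes back at 11. It gives up the leaving group on the dienophile and reaches the aromatic level by oxidation. Luche reduction of the side-chain ketone of 6 (NaBH4, CeCl3, MeOH, −40 °C; the acylpyranone is an unreactive vinylogous acid anion under these conditions) should give the carbinol F1 as a pair of C4a epimers. Acid-catalysed dehydration toward the acidic C5–H (TsOH cat., PhMe, 70 °C) should give the (E)-alkenylpyranone F2. Heating F2 (o-dichlorobenzene, 180 °C) should effect a normal-demand intramolecular pyranone–alkene Diels–Alder reaction to the bridged lactone F3, which loses CO2 to the cyclohexadiene F4. Dehydrogenation with DDQ in the same flask would give 11.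

Step 2. The strongly basic dianion may take a proton from the ester α-position of 4, with β-elimination of silanolate, or attack the acylpyranone instead of the ester. The fallback sets out from 5 and 2 and comes back at 6. It inverts the order of the two acylations so that the Claisen step is run before the first pyranone is in the molecule. 5 is capped (BnBr, K2CO3, DMF) as the benzyl ether F5. The 6-methyl group of F5 is lithiated (LDA, THF, −78 °C) and acylated by the methyl ester of 2, held as its lithium carboxylate, to give the keto acid F6. F6 then C-acylates 1 under the conditions of step 1 to give the benzyl-protected diketone F7, and hydrogenolysis (H2, Pd/C, EtOAc) returns 6.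

Step 4. Acid or fluoride may induce β-elimination of the C3 oxygen from the β-oxygenated tetralone, with aromatization to a naphthalene-1,8-diol. The fallback sets out from 6 and comes back at 12. It moves the removal of the TBS group ahead of the benzannulation, where no aromatization can drive elimination. Aqueous HF in MeCN converts 6 into the hydroxy diketone F8. BSA then silylates all four acidic positions to the tetrakis-TMS enol ether F9, so the C3 hydroxyl travels as a TMS ether. Thermolysis as in step 3 leads through the cycloadduct F10 and the cyclohexadiene F11 to the tris-TMS ether F12. Methanolysis with citric acid in MeOH at rt cleaves all three TMS ethers and gives 12 without a separate late deprotection.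

Further compounds
F1 | step 3 | 4-hydroxy-3-[(3S)-3-[(tert-butyldimethylsilyl)oxy]-5-hydroxy-6-(4-hydroxy-2-oxo-2H-pyran-6-yl)hexanoyl]-6-phenyl-2H-pyran-2-one (C5 epimers of the chain) | O=C(C[C@@H](O[Si](C)(C)C(C)(C)C)CC(O)Cc1cc(O)cc(=O)o1)c1c(O)cc(-c2ccccc2)oc1=O
F2 | step 3 | 4-hydroxy-3-[(3S,5E)-3-[(tert-butyldimethylsilyl)oxy]-6-(4-hydroxy-2-oxo-2H-pyran-6-yl)hex-5-enoyl]-6-phenyl-2H-pyran-2-one | O=C(C[C@@H](O[Si](C)(C)C(C)(C)C)C/C=C/c1cc(O)cc(=O)o1)c1c(O)cc(-c2ccccc2)oc1=O
F3 | step 3 | bridged lactone cycloadduct of F2 (new stereocentres transient and not defined) | O=C1C[C@@H](O[Si](C)(C)C(C)(C)C)CC2C(c3cc(O)cc(=O)o3)C4(c5ccccc5)C=C(O)C12C(=O)O4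
F4 | step 3 | cyclohexadiene from F3 by loss of CO2 (4a,5-dihydro form of 11) | O=C1C[C@@H](O[Si](C)(C)C(C)(C)C)CC2C(c3cc(O)cc(=O)o3)C(c3ccccc3)=CC(O)=C12
F5 | step 2 | 4-(benzyloxy)-6-methyl-2H-pyran-2-one | Cc1cc(OCc2ccccc2)cc(=O)o1
F6 | step 2 | (3S)-6-[4-(benzyloxy)-2-oxo-2H-pyran-6-yl]-3-[(tert-butyldimethylsilyl)oxy]-5-oxohexanoic acid | OC(=O)C[C@@H](O[Si](C)(C)C(C)(C)C)CC(=O)Cc1cc(OCc2ccccc2)cc(=O)o1
F7 | step 2 | 3-[(3S)-6-[4-(benzyloxy)-2-oxo-2H-pyran-6-yl]-3-[(tert-butyldimethylsilyl)oxy]-5-oxohexanoyl]-4-hydroxy-6-phenyl-2H-pyran-2-one | O=C(C[C@@H](O[Si](C)(C)C(C)(C)C)CC(=O)Cc1cc(OCc2ccccc2)cc(=O)o1)c1c(O)cc(-c2ccccc2)oc1=O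
F8 | step 4 | 4-hydroxy-3-[(3S)-3-hydroxy-6-(4-hydroxy-2-oxo-2H-pyran-6-yl)-5-oxohexanoyl]-6-phenyl-2H-pyran-2-one | O=C(C[C@@H](O)CC(=O)Cc1cc(O)cc(=O)o1)c1c(O)cc(-c2ccccc2)oc1=O
F9 | step 4 | tetrakis-TMS enol ether of F8 (enol ether geometry not defined) | O=C(C[C@@H](O[Si](C)(C)C)CC(O[Si](C)(C)C)=Cc1cc(O[Si](C)(C)C)cc(=O)o1)c1c(O[Si](C)(C)C)cc(-c2ccccc2)oc1=O
F10 | step 4 | bridged lactone cycloadduct of F9 (new stereocentres transient and not defined) | O=C1C[C@@H](O[Si](C)(C)C)CC2(O[Si](C)(C)C)C(c3cc(O[Si](C)(C)C)cc(=O)o3)C4(c5ccccc5)C=C(O[Si](C)(C)C)C12C(=O)O4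
F11 | step 4 | cyclohexadiene from F10 by loss of CO2 | O=C1C[C@@H](O[Si](C)(C)C)CC2(O[Si](C)(C)C)C(c3cc(O[Si](C)(C)C)cc(=O)o3)C(c3ccccc3)=CC(O[Si](C)(C)C)=C12
F12 | step 4 | tris-TMS ether of 12 (3-O, 8-O and pyranone 4-O silylated) | O=C1C[C@@H](O[Si](C)(C)C)Cc2c1c(O[Si](C)(C)C)cc(-c1ccccc1)c2-c1cc(O[Si](C)(C)C)cc(=O)o1
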